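**Retrosynthetic overview**
1. Target 32 comes from ketone 29: the oxirane is added last by methylene transfer to C12, the prenyl terminus by cross-metathesis, and the C12 oxygen from a C–B bond (bicyclo[9.3.1]pentadecane numbering of 32: C1 and C11 bridgeheads, C15 the one-carbon bridge).
2. Key disconnection: bonds C1–C15 and C11–C12, made together by an intramolecular Diels–Alder reaction of the acyclic pentaenal 21.
3. Enabling feature: the quaternary C15 carries the formyl group and lies between both bridgeheads in the six-membered ring C15–C1–C14–C13–C12–C11. This is the retron of a 2-substituted (E)-enal dienophile (C15=C11) and a diene C1=C14–C13=C12; since the C2–C10 chain ties C1 to C11, the same cycloaddition closes the twelve-membered ring C15–C1–C2…C10–C11 in the bridged, in,out fashion.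
4. Pentaenal 21 is built from two syn-carbocuprations of propyne (both (Z)-trisubstituted alkenes), a dienylboronate allylic bromide and a directed aldol condensation.
5. Ring order: the six-membered and twelve-membered carbocycles close in step 9 (the twelve-membered ring is complete only when C1–C15 forms; no carbocycle is closed after it); the oxirane follows in step 15.

Key step: step 9

Assumption: the (R)-configured oxazaborolidinium ion of step 9 is taken to expose the enal face that leads to 22, as the formyl C–H···O binding model for 2-substituted enals predicts; the mirror-image catalyst would be used in the same way if the opposite sense were found.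

Step 1
Reactants: 1 (2E)-pent-2-en-4-yn-1-ol
Product: 2 (3E)-5-bromopent-3-en-1-yne
Conditions: CBr4, PPh3, CH2Cl2, 0 °C
Reagents that add atoms: tetrabromomethane, BrC(Br)(Br)Br
Why: Appel reaction; the primary allylic alcohol is displaced at carbon and the (E)-alkene and the alkyne are not touched.

Step 2
Reactants: 2 (3E)-5-bromopent-3-en-1-yne
Product: 3 2-[(1E,3E)-5-bromopenta-1,3-dien-1-yl]-4,4,5,5-tetramethyl-1,3,2-dioxaborolane
Conditions: pinacolborane, (c-C6H11)2BH (5 mol%), neat, 20 °C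
Reagents that add atoms: pinacolborane, [H]B1OC(C)(C)C(C)(C)O1
Why: Borane-catalysed hydroboration of the terminal alkyne; syn addition with boron on the terminal carbon should give the new (E)-alkenylboronate, and the allylic bromide is inert to the borane.

Step 3
Reactants: 4 2-(2-bromoethyl)-1,3-dioxolane; 5 propyne; 6 oxirane
Product: 9 (3Z)-6-(1,3-dioxolan-2-yl)-4-methylhex-3-en-1-ol, via Grignard reagent 7 (not isolated), via alkenylcopper 8 (not isolated)
Conditions: Mg, THF, 30 °C; CuBr·SMe2 (0.5 equiv), Et2O/Me2S, −45 °C; propyne, −25 °C; oxirane, −25 → 0 °C; aq. NH4Cl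
Reagents that add atoms: none
Why: Syn-carbocupration of propyne puts the alkyl group on C2 and copper on C1 on the same side, and the alkenylcopper opens oxirane with retention, so the (Z)-trisubstituted alkene follows from the mechanism.

Step 4
Reactants: 9 (3Z)-6-(1,3-dioxolan-2-yl)-4-methylhex-3-en-1-ol
Product: 10 2-[(3Z)-6-bromo-3-methylhex-3-en-1-yl]-1,3-dioxolane
Conditions: CBr4, PPh3, 2,6-lutidine, CH2Cl2, 0 °C
Reagents that add atoms: tetrabromomethane, BrC(Br)(Br)Br
Why: Appel reaction at the primary homoallylic alcohol; the buffered neutral conditions should keep the acetal and the alkene geometry.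

Step 5
Reactants: 10 2-[(3Z)-6-bromo-3-methylhex-3-en-1-yl]-1,3-dioxolane; 5 propyne; 3 2-[(1E,3E)-5-bromopenta-1,3-dien-1-yl]-4,4,5,5-tetramethyl-1,3,2-dioxaborolane
Product: 14 2-[(3Z,7Z,10E,12E)-3,7-dimethyl-13-(4,4,5,5-tetramethyl-1,3,2-dioxaborolan-2-yl)trideca-3,7,10,12-tetraen-1-yl]-1,3-dioxolane, via Grignard reagent 11 (not isolated), via alkenylcopper 12 (not isolated), via alkenylzinc bromide 13 (not isolated)
Conditions: Mg, Et2O, 35 °C; CuBr·SMe2 (1 equiv), Et2O/Me2S, −45 °C; propyne, −25 °C; ZnBr2, THF, −20 °C; 3, Pd(PPh3)4 (3 mol%), −20 → 20 °C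
Reagents that add atoms: none
Why: A second syn-carbocupration sets the other (Z)-alkene; after copper-to-zinc exchange a palladium-catalysed alkenyl–allyl (Negishi-type) coupling should join the alkenyl carbon to the primary end of the pentadienyl bromide with retention of all alkene geometries and without touching the boronate.

Step 6
Reactants: 14 2-[(3Z,7Z,10E,12E)-3,7-dimethyl-13-(4,4,5,5-tetramethyl-1,3,2-dioxaborolan-2-yl)trideca-3,7,10,12-tetraen-1-yl]-1,3-dioxolane
Product: 15 (4Z,8Z,11E,13E)-4,8-dimethyl-14-(4,4,5,5-tetramethyl-1,3,2-dioxaborolan-2-yl)tetradeca-4,8,11,13-tetraenal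
Conditions: 1 M HCl, THF, 20 °C
Reagents that add atoms: water, O
Why: Acid hydrolysis of the dioxolane; the pinacol boronate and the skipped polyene should tolerate dilute acid at room temperature.

Step 7
Reactants: 16 hex-5-enal; 17 cyclohexanamine
Product: 18 N-cyclohexylhex-5-en-1-imine
Conditions: MgSO4, Et2O, 0 → 20 °C
Reagents that add atoms: none
Why: Condensation of an aldehyde with a primary amine to the imine, driven by removal of water.

Step 8
Reactants: 18 N-cyclohexylhex-5-en-1-imine; 15 (4Z,8Z,11E,13E)-4,8-dimethyl-14-(4,4,5,5-tetramethyl-1,3,2-dioxaborolan-2-yl)tetradeca-4,8,11,13-tetraenal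
Product: 21 (2E,6Z,10Z,13E,15E)-2-(but-3-en-1-yl)-6,10-dimethyl-16-(4,4,5,5-tetramethyl-1,3,2-dioxaborolan-2-yl)hexadeca-2,6,10,13,15-pentaenal, via lithiated imine 19 (not isolated), via aldol adduct 20 (not isolated)
Conditions: LiN(i-Pr)2, THF, −78 °C; 15, −78 → −30 °C; oxalic acid, H2O/THF, 20 °C
Reagents that add atoms: water, O
Why: Directed aldol condensation through the metallated imine; addition to the aldehyde, then acid-promoted dehydration and imine hydrolysis should give the thermodynamically preferred (E)-2-alkylenal (formyl trans to the chain).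

Step 9
Reactants: 21 (2E,6Z,10Z,13E,15E)-2-(but-3-en-1-yl)-6,10-dimethyl-16-(4,4,5,5-tetramethyl-1,3,2-dioxaborolan-2-yl)hexadeca-2,6,10,13,15-pentaenal
Product: 22 (1S,3Z,7Z,11S,12R,15R)-15-(but-3-en-1-yl)-4,8-dimethyl-12-(4,4,5,5-tetramethyl-1,3,2-dioxaborolan-2-yl)bicyclo[9.3.1]pentadeca-3,7,13-triene-15-carbaldehyde
Conditions: (3aR)-1-(2-methylphenyl)-3,3-diphenyltetrahydro-1H,3H-pyrrolo[1,2-c][1,3,2]oxazaborole/HN(SO2CF3)2 (1:1, 30 mol%), CH2Cl2, −40 → −20 °C, slow addition of 21 (final 0.002 M)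
Reagents that add atoms: none
Why: The boron Lewis acid binds the formyl oxygen of the (E)-2-alkylenal and the tethered (1E,3E)-dienylboronate adds to the enal C=C in a concerted, asynchronous [4+2] cycloaddition whose leading bond joins the enal β-carbon (future C11) to the boron-bearing diene terminus (future C12). The closest known reaction types are the oxazaborolidinium-catalysed enantioselective intramolecular Diels–Alder reaction of 2-substituted trienals and the macrocyclising intramolecular Diels–Alder reactions in which an eleven- to fourteen-membered carbocycle closes together with the cyclohexene. The six-membered ring closes by the [4+2] addition, and the twelve-membered ring closes in the same event in the bridged mode, because the nine-carbon tether joins the diene terminus (C1) to the dienophile β-carbon (C11) while C1 bonds to the α-carbon (C15). C15 and C11 (side chain cis to the C10 arm, formyl trans to it) follow from the (E)-enal by suprafacial addition, C1 (C2 arm cis to formyl, hence C2 and C10 arms trans, the in,out bridge) from the endo position of the formyl group, C12 (boron cis to the C2 arm) from the (E,E)-diene, and the absolute sense from the catalyst, which shields one face of the bound s-trans enal. The step needs bridged over fused (eleven-membered) regiochemistry, secured by the ortho preference of the alkyl-substituted diene terminus for the formyl-bearing carbon and by the reluctance of the boryl-bearing terminus to bond to the fully substituted C15, and endo over exo selectivity, secured by the Lewis acid and by a tether that runs unhindered on the open side of the dienophile only when formyl is endo. High dilution by slow addition holds back intermolecular cycloaddition, and the side chain is kept as a terminal alkene until step 10 so that no nucleophilic trisubstituted alkene lies five atoms from the activated β-carbon.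

Step 10
Reactants: 22 (1S,3Z,7Z,11S,12R,15R)-15-(but-3-en-1-yl)-4,8-dimethyl-12-(4,4,5,5-tetramethyl-1,3,2-dioxaborolan-2-yl)bicyclo[9.3.1]pentadeca-3,7,13-triene-15-carbaldehyde; 23 2-methylbut-2-ene
Product: 24 (1S,3Z,7Z,11S,12R,15R)-4,8-dimethyl-15-(4-methylpent-3-en-1-yl)-12-(4,4,5,5-tetramethyl-1,3,2-dioxaborolan-2-yl)bicyclo[9.3.1]pentadeca-3,7,13-triene-15-carbaldehyde
Conditions: second-generation Hoveyda–Grubbs catalyst RuCl2(H2IMes)(=CH-C6H4-2-O-i-Pr) (5 mol%), 2-methylbut-2-ene (excess), CH2Cl2, 40 °C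
Reagents that add atoms: none
Why: Olefin cross-metathesis of the only monosubstituted alkene with 2-methylbut-2-ene builds the prenyl terminus; the ring alkenes are trisubstituted or part of an unstrained cyclohexene and should not react.

Step 11
Reactants: 24 (1S,3Z,7Z,11S,12R,15R)-4,8-dimethyl-15-(4-methylpent-3-en-1-yl)-12-(4,4,5,5-tetramethyl-1,3,2-dioxaborolan-2-yl)bicyclo[9.3.1]pentadeca-3,7,13-triene-15-carbaldehyde
Product: 26 (1S,3Z,7Z,11R,12R,15S)-15-(hydroxymethyl)-4,8-dimethyl-15-(4-methylpent-3-en-1-yl)bicyclo[9.3.1]pentadeca-3,7,13-trien-12-ol, via primary alcohol 25 (not isolated)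
Conditions: NaBH4, MeOH/THF, 0 °C; then NaOH, H2O2, H2O, 0 → 20 °C
Reagents that add atoms: hydrogen peroxide, OO
Why: Hydride reduction of the aldehyde, then oxidation of the allylic C–B bond, which proceeds with retention at C12 and without allylic shift (this stereocentre is removed in step 12).

Step 12
Reactants: 26 (1S,3Z,7Z,11R,12R,15S)-15-(hydroxymethyl)-4,8-dimethyl-15-(4-methylpent-3-en-1-yl)bicyclo[9.3.1]pentadeca-3,7,13-trien-12-ol
Product: 27 (1S,3Z,7Z,11R,15S)-15-(hydroxymethyl)-4,8-dimethyl-15-(4-methylpent-3-en-1-yl)bicyclo[9.3.1]pentadeca-3,7,13-trien-12-one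
Conditions: MnO2 (excess), CH2Cl2, 20 °C
Reagents that add atoms: none
Why: MnO2 oxidises only the allylic secondary alcohol; the saturated neopentyl primary alcohol should stay.

Step 13
Reactants: 27 (1S,3Z,7Z,11R,15S)-15-(hydroxymethyl)-4,8-dimethyl-15-(4-methylpent-3-en-1-yl)bicyclo[9.3.1]pentadeca-3,7,13-trien-12-one
Product: 28 (1S,3Z,7Z,11R,15S)-15-{[(tert-butyldimethylsilyl)oxy]methyl}-4,8-dimethyl-15-(4-methylpent-3-en-1-yl)bicyclo[9.3.1]pentadeca-3,7,13-trien-12-one
Conditions: TBSOTf, 2,6-lutidine, CH2Cl2, −78 °C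
Reagents that add atoms: tert-butyldimethylsilyl trifluoromethanesulfonate, CC(C)(C)[Si](C)(C)OS(=O)(=O)C(F)(F)F
Why: Silylation of the hindered primary alcohol masks the future formyl carbon for the hydride and ylide steps; at the enone stage no hemiketal can compete.

Step 14
Reactants: 28 (1S,3Z,7Z,11R,15S)-15-{[(tert-butyldimethylsilyl)oxy]methyl}-4,8-dimethyl-15-(4-methylpent-3-en-1-yl)bicyclo[9.3.1]pentadeca-3,7,13-trien-12-one
Product: 29 (1R,3Z,7Z,11R,15S)-15-{[(tert-butyldimethylsilyl)oxy]methyl}-4,8-dimethyl-15-(4-methylpent-3-en-1-yl)bicyclo[9.3.1]pentadeca-3,7-dien-12-one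
Conditions: [(Ph3P)CuH]6 (0.4 equiv), C6H6, H2O (5 equiv), 20 °C
Reagents that add atoms: none
Why: Conjugate reduction with Stryker's reagent; copper hydride adds only to C14 of the enone, isolated alkenes and the silyl ether are left, and no stereocentre is formed.

Step 15
Reactants: 29 (1R,3Z,7Z,11R,15S)-15-{[(tert-butyldimethylsilyl)oxy]methyl}-4,8-dimethyl-15-(4-methylpent-3-en-1-yl)bicyclo[9.3.1]pentadeca-3,7-dien-12-one
Product: 30 tert-butyl(dimethyl){[(1R,3Z,7Z,11R,12S,15S)-4,8-dimethyl-15-(4-methylpent-3-en-1-yl)spiro[bicyclo[9.3.1]pentadeca-3,7-diene-12,2'-oxiran]-15-yl]methoxy}silane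
Conditions: Me3SI, KN(SiMe3)2, THF, −10 °C; then 29, −10 → 0 °C
Reagents that add atoms: trimethylsulfonium iodide, C[S+](C)C.[I-]
Why: Corey–Chaykovsky epoxidation; the irreversible addition of dimethylsulfonium methylide to the C12 ketone should come from the upper face, because the lower face is shielded by the C10 arm on the neighbouring C11 and by the axial C15 side chain, which puts CH2 up and oxygen down (12S).

Step 16
Reactants: 30 tert-butyl(dimethyl){[(1R,3Z,7Z,11R,12S,15S)-4,8-dimethyl-15-(4-methylpent-3-en-1-yl)spiro[bicyclo[9.3.1]pentadeca-3,7-diene-12,2'-oxiran]-15-yl]methoxy}silane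
Product: 31 [(1R,3Z,7Z,11R,12S,15S)-4,8-dimethyl-15-(4-methylpent-3-en-1-yl)spiro[bicyclo[9.3.1]pentadeca-3,7-diene-12,2'-oxiran]-15-yl]methanol
Conditions: Bu4NF, AcOH (1:1), THF, 20 °C
Reagents that add atoms: none
Why: Fluoride cleavage of the silyl ether; buffering with acetic acid should keep the free alkoxide from opening the oxirane.

Step 17
Reactants: 31 [(1R,3Z,7Z,11R,12S,15S)-4,8-dimethyl-15-(4-methylpent-3-en-1-yl)spiro[bicyclo[9.3.1]pentadeca-3,7-diene-12,2'-oxiran]-15-yl]methanol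
Product: 32 (1R,3Z,7Z,11R,12S,15S)-4,8-dimethyl-15-(4-methylpent-3-en-1-yl)spiro[bicyclo[9.3.1]pentadeca-3,7-diene-12,2'-oxirane]-15-carbaldehyde
Conditions: Dess–Martin periodinane, pyridine, CH2Cl2, 0 → 20 °C
Reagents that add atoms: none
Why: Dess–Martin oxidation of the primary alcohol to the non-enolisable aldehyde under buffered, non-acidic conditions that the oxirane and the alkenes should survive.

**Compound list**
1 | (2E)-pent-2-en-4-yn-1-ol | OC/C=C/C#C | starting material
2 | (3E)-5-bromopent-3-en-1-yne | BrC/C=C/C#C | intermediate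
3 | 2-[(1E,3E)-5-bromopenta-1,3-dien-1-yl]-4,4,5,5-tetramethyl-1,3,2-dioxaborolane | BrC/C=C/C=C/B1OC(C)(C)C(C)(C)O1 | intermediate
4 | 2-(2-bromoethyl)-1,3-dioxolane | BrCCC1OCCO1 | starting material
5 | propyne | CC#C | starting material
6 | oxirane | C1CO1 | starting material
7 | [2-(1,3-dioxolan-2-yl)ethyl]magnesium bromide | O1CCOC1CC[Mg]Br | intermediate
8 | [(1Z)-4-(1,3-dioxolan-2-yl)-2-methylbut-1-en-1-yl]copper | O1CCOC1CC/C(C)=C\[Cu] | intermediate
9 | (3Z)-6-(1,3-dioxolan-2-yl)-4-methylhex-3-en-1-ol | O1CCOC1CC/C(C)=C\CCO | intermediate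
10 | 2-[(3Z)-6-bromo-3-methylhex-3-en-1-yl]-1,3-dioxolane | O1CCOC1CC/C(C)=C\CCBr | intermediate
11 | [(3Z)-6-(1,3-dioxolan-2-yl)-4-methylhex-3-en-1-yl]magnesium bromide | O1CCOC1CC/C(C)=C\CC[Mg]Br | intermediate
12 | [(1Z,5Z)-8-(1,3-dioxolan-2-yl)-2,6-dimethylocta-1,5-dien-1-yl]copper | O1CCOC1CC/C(C)=C\CC/C(C)=C\[Cu] | intermediate
13 | bromo[(1Z,5Z)-8-(1,3-dioxolan-2-yl)-2,6-dimethylocta-1,5-dien-1-yl]zinc | O1CCOC1CC/C(C)=C\CC/C(C)=C\[Zn]Br | intermediate
14 | 2-[(3Z,7Z,10E,12E)-3,7-dimethyl-13-(4,4,5,5-tetramethyl-1,3,2-dioxaborolan-2-yl)trideca-3,7,10,12-tetraen-1-yl]-1,3-dioxolane | O1CCOC1CC/C(C)=C\CC/C(C)=C\C/C=C/C=C/B1OC(C)(C)C(C)(C)O1 | intermediate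
15 | (4Z,8Z,11E,13E)-4,8-dimethyl-14-(4,4,5,5-tetramethyl-1,3,2-dioxaborolan-2-yl)tetradeca-4,8,11,13-tetraenal | O=CCC/C(C)=C\CC/C(C)=C\C/C=C/C=C/B1OC(C)(C)C(C)(C)O1 | intermediate
16 | hex-5-enal | C=CCCCC=O | starting material
17 | cyclohexanamine | NC1CCCCC1 | starting material
18 | N-cyclohexylhex-5-en-1-imine | C=CCCCC=NC1CCCCC1 | intermediate
19 | lithium cyclohexyl[(1E)-hexa-1,5-dien-1-yl]azanide | [Li]N(C1CCCCC1)/C=C/CCC=C | intermediate
20 | (6Z,10Z,13E,15E)-2-(but-3-en-1-yl)-1-(cyclohexylimino)-6,10-dimethyl-16-(4,4,5,5-tetramethyl-1,3,2-dioxaborolan-2-yl)hexadeca-6,10,13,15-tetraen-3-ol (mixture of diastereomers) | C=CCCC(C=NC1CCCCC1)C(O)CC/C(C)=C\CC/C(C)=C\C/C=C/C=C/B1OC(C)(C)C(C)(C)O1 | intermediate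
21 | (2E,6Z,10Z,13E,15E)-2-(but-3-en-1-yl)-6,10-dimethyl-16-(4,4,5,5-tetramethyl-1,3,2-dioxaborolan-2-yl)hexadeca-2,6,10,13,15-pentaenal | O=C/C(CCC=C)=C/CC/C(C)=C\CC/C(C)=C\C/C=C/C=C/B1OC(C)(C)C(C)(C)O1 | intermediate
22 | (1S,3Z,7Z,11S,12R,15R)-15-(but-3-en-1-yl)-4,8-dimethyl-12-(4,4,5,5-tetramethyl-1,3,2-dioxaborolan-2-yl)bicyclo[9.3.1]pentadeca-3,7,13-triene-15-carbaldehyde | C=CCC[C@]1(C=O)[C@H]2C/C=C(/C)CC/C=C(/C)CC[C@H]1[C@H](B3OC(C)(C)C(C)(C)O3)C=C2 | intermediate
23 | 2-methylbut-2-ene | CC=C(C)C | starting material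
24 | (1S,3Z,7Z,11S,12R,15R)-4,8-dimethyl-15-(4-methylpent-3-en-1-yl)-12-(4,4,5,5-tetramethyl-1,3,2-dioxaborolan-2-yl)bicyclo[9.3.1]pentadeca-3,7,13-triene-15-carbaldehyde | CC(C)=CCC[C@]1(C=O)[C@H]2C/C=C(/C)CC/C=C(/C)CC[C@H]1[C@H](B3OC(C)(C)C(C)(C)O3)C=C2 | intermediate
25 | [(1S,3Z,7Z,11S,12R,15R)-4,8-dimethyl-15-(4-methylpent-3-en-1-yl)-12-(4,4,5,5-tetramethyl-1,3,2-dioxaborolan-2-yl)bicyclo[9.3.1]pentadeca-3,7,13-trien-15-yl]methanol | CC(C)=CCC[C@]1(CO)[C@H]2C/C=C(/C)CC/C=C(/C)CC[C@H]1[C@H](B3OC(C)(C)C(C)(C)O3)C=C2 | intermediate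
26 | (1S,3Z,7Z,11R,12R,15S)-15-(hydroxymethyl)-4,8-dimethyl-15-(4-methylpent-3-en-1-yl)bicyclo[9.3.1]pentadeca-3,7,13-trien-12-ol | CC(C)=CCC[C@]1(CO)[C@H]2C/C=C(/C)CC/C=C(/C)CC[C@H]1[C@H](O)C=C2 | intermediate
27 | (1S,3Z,7Z,11R,15S)-15-(hydroxymethyl)-4,8-dimethyl-15-(4-methylpent-3-en-1-yl)bicyclo[9.3.1]pentadeca-3,7,13-trien-12-one | CC(C)=CCC[C@]1(CO)[C@H]2C/C=C(/C)CC/C=C(/C)CC[C@H]1C(=O)C=C2 | intermediate
28 | (1S,3Z,7Z,11R,15S)-15-{[(tert-butyldimethylsilyl)oxy]methyl}-4,8-dimethyl-15-(4-methylpent-3-en-1-yl)bicyclo[9.3.1]pentadeca-3,7,13-trien-12-one | CC(C)=CCC[C@]1(CO[Si](C)(C)C(C)(C)C)[C@H]2C/C=C(/C)CC/C=C(/C)CC[C@H]1C(=O)C=C2 | intermediate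
29 | (1R,3Z,7Z,11R,15S)-15-{[(tert-butyldimethylsilyl)oxy]methyl}-4,8-dimethyl-15-(4-methylpent-3-en-1-yl)bicyclo[9.3.1]pentadeca-3,7-dien-12-one | CC(C)=CCC[C@]1(CO[Si](C)(C)C(C)(C)C)[C@H]2C/C=C(/C)CC/C=C(/C)CC[C@H]1C(=O)CC2 | intermediate
30 | tert-butyl(dimethyl){[(1R,3Z,7Z,11R,12S,15S)-4,8-dimethyl-15-(4-methylpent-3-en-1-yl)spiro[bicyclo[9.3.1]pentadeca-3,7-diene-12,2'-oxiran]-15-yl]methoxy}silane | CC(C)=CCC[C@]1(CO[Si](C)(C)C(C)(C)C)[C@H]2C/C=C(/C)CC/C=C(/C)CC[C@H]1[C@@]1(CC2)CO1 | intermediate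
31 | [(1R,3Z,7Z,11R,12S,15S)-4,8-dimethyl-15-(4-methylpent-3-en-1-yl)spiro[bicyclo[9.3.1]pentadeca-3,7-diene-12,2'-oxiran]-15-yl]methanol | CC(C)=CCC[C@]1(CO)[C@H]2C/C=C(/C)CC/C=C(/C)CC[C@H]1[C@@]1(CC2)CO1 | intermediate
32 | (1R,3Z,7Z,11R,12S,15S)-4,8-dimethyl-15-(4-methylpent-3-en-1-yl)spiro[bicyclo[9.3.1]pentadeca-3,7-diene-12,2'-oxirane]-15-carbaldehyde | CC(C)=CCC[C@]1(C=O)[C@H]2C/C=C(/C)CC/C=C(/C)CC[C@H]1[C@@]1(CC2)CO1 | target

**Count and risks**
Total step count: 17. Longest linear sequence: 14 steps (steps 3 to 6 and 8 to 17).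

Steps most likely to fail:

Step 9. Process: at the dilution that ring closure needs, the catalysed cycloaddition may be too slow, so that oligomerisation by intermolecular cycloaddition takes over; closure in the exo or the fused mode, or weak facial control, are the other ways it can go wrong. Fallback: the two rings are made in two stages, an intermolecular Diels–Alder reaction followed by a B-alkyl Suzuki–Miyaura ring closure between C8 and C9; it sets out from bromide 3 and comes back to the route at diol 26.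
- The alkenylcopper 8 of step 3 is allylated with 3 to give 2-[(3Z,6E,8E)-3-methyl-9-(4,4,5,5-tetramethyl-1,3,2-dioxaborolan-2-yl)nona-3,6,8-trien-1-yl]-1,3-dioxolane F1.
- Hydrolysis (1 M HCl, THF) gives aldehyde F2, and Stork–Zhao olefination (ethyltriphenylphosphonium iodide, n-BuLi, I2, then NaN(SiMe3)2, THF, −78 °C) gives the (Z)-alkenyl iodide F3.
- Separately, lithiated N-cyclohexylethanimine is alkylated with 5-bromo-2-methylpent-2-ene to the imine F4; its lithio derivative F5 adds to acrolein to give the aldol adduct F6, and oxalic acid then gives the dienal F7.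
- F3 and F7 are combined under the catalyst of step 9 at 0.5 M to give the cyclohexene F8, which has the ring stereocentres of 24 and a vinyl group on C11.
- NaBH4 gives the alcohol F9 and NaOH/H2O2 the diol F10.
- 9-BBN adds to the vinyl group to give the alkylborane F11, and PdCl2(dppf), AsPh3 and Cs2CO3 in DMF/THF/H2O at 0.002 M should close the twelve-membered ring to 26.

Step 15. Process: methylene transfer from the lower face of C12, or deprotonation at C11 of the hindered chair ketone instead of addition, with loss of the C11 configuration. Fallback: the order of events is changed so that the ylide meets the flatter, less hindered enone and the conjugate reduction of step 14 is not needed; it sets out from enone 28 and comes back at 30. Dimethylsulfonium methylide is added 1,2 to the carbonyl group of 28 to give the vinyl oxirane F12, and the ring alkene C13=C14 is then saturated with diimide (2-nitrobenzenesulfonylhydrazide, Et3N, CH2Cl2), which should leave the trisubstituted alkenes alone.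

Step 5. Process: the mixed copper–zinc–palladium sequence may fail at the allylation, by attack at the inner or the boron-bearing carbon of the pentadienyl unit or by breakdown of the boronate in the organometallic mixture. Fallback: the alkenyl metal is isolated as a stable stannane and joined under neutral conditions; it sets out from bromide 10 and comes back at 14. The alkenylcopper 12, made as in step 5, is quenched with Bu3SnCl to give the (Z)-alkenylstannane F13, which is purified and coupled with 3 in a Stille reaction (Pd2(dba)3, AsPh3, THF, 50 °C).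

Further compounds
F1 | step 9 | 2-[(3Z,6E,8E)-3-methyl-9-(4,4,5,5-tetramethyl-1,3,2-dioxaborolan-2-yl)nona-3,6,8-trien-1-yl]-1,3-dioxolane | O1CCOC1CC/C(C)=C\C/C=C/C=C/B1OC(C)(C)C(C)(C)O1
F2 | step 9 | (4Z,7E,9E)-4-methyl-10-(4,4,5,5-tetramethyl-1,3,2-dioxaborolan-2-yl)deca-4,7,9-trienal | O=CCC/C(C)=C\C/C=C/C=C/B1OC(C)(C)C(C)(C)O1
F3 | step 9 | 2-[(1E,3E,6Z,10Z)-11-iodo-7-methyldodeca-1,3,6,10-tetraen-1-yl]-4,4,5,5-tetramethyl-1,3,2-dioxaborolane | C/C(I)=C/CC/C(C)=C\C/C=C/C=C/B1OC(C)(C)C(C)(C)O1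
F4 | step 9 | N-cyclohexyl-6-methylhept-5-en-1-imine | CC(C)=CCCCC=NC1CCCCC1
F5 | step 9 | lithium cyclohexyl(6-methylhepta-1,5-dien-1-yl)azanide | [Li]N(C1CCCCC1)C=CCCC=C(C)C
F6 | step 9 | 4-[(cyclohexylimino)methyl]-8-methylnona-1,7-dien-3-ol | C=CC(O)C(CCC=C(C)C)C=NC1CCCCC1
F7 | step 9 | (2E)-2-(4-methylpent-3-en-1-yl)penta-2,4-dienal | O=C/C(CCC=C(C)C)=C/C=C
F8 | step 9 | 6-ethenyl-2-[(2Z,6Z)-7-iodo-3-methylocta-2,6-dien-1-yl]-1-(4-methylpent-3-en-1-yl)-5-(4,4,5,5-tetramethyl-1,3,2-dioxaborolan-2-yl)cyclohex-3-ene-1-carbaldehyde (ring stereocentres as in 24) | CC(C)=CCC[C@]1(C=O)[C@@H](C/C=C(/C)CC/C=C(/C)I)C=C[C@@H](B2OC(C)(C)C(C)(C)O2)[C@@H]1C=C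
F9 | step 9 | {6-ethenyl-2-[(2Z,6Z)-7-iodo-3-methylocta-2,6-dien-1-yl]-1-(4-methylpent-3-en-1-yl)-5-(4,4,5,5-tetramethyl-1,3,2-dioxaborolan-2-yl)cyclohex-3-en-1-yl}methanol (ring stereocentres as in 25) | CC(C)=CCC[C@]1(CO)[C@@H](C/C=C(/C)CC/C=C(/C)I)C=C[C@@H](B2OC(C)(C)C(C)(C)O2)[C@@H]1C=C
F10 | step 9 | 6-ethenyl-5-(hydroxymethyl)-4-[(2Z,6Z)-7-iodo-3-methylocta-2,6-dien-1-yl]-5-(4-methylpent-3-en-1-yl)cyclohex-2-en-1-ol (ring stereocentres as in 26) | CC(C)=CCC[C@]1(CO)[C@@H](C/C=C(/C)CC/C=C(/C)I)C=C[C@@H](O)[C@@H]1C=C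
F11 | step 9 | 6-[2-(9-borabicyclo[3.3.1]nonan-9-yl)ethyl]-5-(hydroxymethyl)-4-[(2Z,6Z)-7-iodo-3-methylocta-2,6-dien-1-yl]-5-(4-methylpent-3-en-1-yl)cyclohex-2-en-1-ol (ring stereocentres as in 26) | CC(C)=CCC[C@]1(CO)[C@@H](C/C=C(/C)CC/C=C(/C)I)C=C[C@@H](O)[C@@H]1CCB1C2CCCC1CCC2
F12 | step 15 | tert-butyl(dimethyl){[(3Z,7Z)-4,8-dimethyl-15-(4-methylpent-3-en-1-yl)spiro[bicyclo[9.3.1]pentadeca-3,7,13-triene-12,2'-oxiran]-15-yl]methoxy}silane (stereocentres as in 30) | CC(C)=CCC[C@]1(CO[Si](C)(C)C(C)(C)C)[C@H]2C/C=C(/C)CC/C=C(/C)CC[C@H]1[C@@]1(C=C2)CO1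
F13 | step 5 | tributyl[(1Z,5Z)-8-(1,3-dioxolan-2-yl)-2,6-dimethylocta-1,5-dien-1-yl]stannane | O1CCOC1CC/C(C)=C\CC/C(C)=C\[Sn](CCCC)(CCCC)CCCC
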